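The target, 4-[(2,4-dimethoxy-6-pentylbenzoyl)oxy]-2-heptyl-6-methoxybenzoic acid, is a depside made of two benzene rings joined by an aryl ester.

**Assumption:** the SMILES contains no stereocentre or stereogenic double bond. The target is achiral, so no enantiomer has to be set or protected.

## Retrosynthetic overview
1. The target acid comes from its tert-butyl ester by acidolysis in the last step.
2. The depside link is cut at the aryl C4–O bond of ring B, not at the acyl carbon. This gives the ring A carboxylic acid and the C4–H bond of tert-butyl 2-heptyl-6-methoxybenzoate, joined in one pot by Ir borylation and Cu acyloxylation.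
3. The ring A acid comes from 2,4-dimethoxy-6-methylbenzoic acid and 1-bromobutane by lateral alkylation.
4. The ring B ester comes from 2-methoxy-6-methylbenzoic acid and 1-bromohexane by lateral alkylation, followed by tert-butyl ester formation.
5. No ring is built. Both benzene rings are bought intact, elaborated separately and joined in step 4.

## Route

**Step 1**
Reactants: 1 2,4-dimethoxy-6-methylbenzoic acid; 2 1-bromobutane
Product: 4 2,4-dimethoxy-6-pentylbenzoic acid, via ring A benzylic dianion 3 (not isolated)
Conditions: LiN(i-Pr)2 (2.3 equiv, commercial solution), THF, −78 to −20 °C, 1 h; 2 (1.2 equiv), −78 °C to rt; 1 M HCl work-up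
Reagents that add atoms: lithium diisopropylamide, [Li+].CC(C)[N-]C(C)C (its lithium is held only in 3; nothing of it stays in 4)
Why: Lateral (benzylic) lithiation of an ortho-toluic acid followed by SN2 alkylation; the lithium carboxylate directs and stabilises the benzylic carbanion, which is much more nucleophilic than the carboxylate oxygen and takes up the primary bromide at carbon only, and no stereocentre is formed.

**Step 2**
Reactants: 5 2-methoxy-6-methylbenzoic acid; 6 1-bromohexane
Product: 8 2-heptyl-6-methoxybenzoic acid, via ring B benzylic dianion 7 (not isolated)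
Conditions: LiN(i-Pr)2 (2.2 equiv, commercial solution), THF, −78 to −20 °C, 1 h; 6 (1.1 equiv), −78 °C to rt; 1 M HCl work-up
Reagents that add atoms: lithium diisopropylamide, [Li+].CC(C)[N-]C(C)C (its lithium is held only in 7; nothing of it stays in 8)
Why: The same lateral lithiation and SN2 alkylation, here on the substrate class long used to grow 6-alkyl chains of salicylate-type acids; the product is purified by acid–base extraction and no stereocentre is formed.

**Step 3**
Reactants: 8 2-heptyl-6-methoxybenzoic acid
Product: 9 tert-butyl 2-heptyl-6-methoxybenzoate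
Conditions: tert-butyl 2,2,2-trichloroacetimidate (2 equiv), BF3·OEt2 (10 mol%), CH2Cl2/cyclohexane, rt, 16 h
Reagents that add atoms: tert-butyl 2,2,2-trichloroacetimidate, CC(C)(C)OC(=N)C(Cl)(Cl)Cl
Why: Trichloroacetimidate esterification (SN1-type O-alkylation), in which the carboxyl oxygen captures a tert-butyl cation so the di-ortho-hindered acyl carbon is never attacked; the tert-butyl group carries no aryl C–H that could compete in step 4.

**Step 4**
Reactants: 9 tert-butyl 2-heptyl-6-methoxybenzoate (1.5 equiv); 4 2,4-dimethoxy-6-pentylbenzoic acid (1.0 equiv)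
Product: 11 tert-butyl 4-[(2,4-dimethoxy-6-pentylbenzoyl)oxy]-2-heptyl-6-methoxybenzoate, via aryl pinacol boronate 10 (not isolated)
Conditions: [Ir(OMe)(cod)]2 (1.5 mol%), 4,4'-di-tert-butyl-2,2'-bipyridine (3 mol%), B2pin2 (1.0 equiv to 9), THF, 80 °C (sealed), 12 h; evaporate; then 4, Cu(OTf)2 (20 mol%), Et3N (2 equiv), B(OH)3 (2 equiv), 4 Å MS, MeCN, O2 (1 atm), 70 °C, 24 h
Reagents that add atoms: bis(pinacolato)diboron, CC1(C)OB(OC1(C)C)B1OC(C)(C)C(C)(C)O1 (its boryl group is held only in 10; nothing of it stays in 11)
Why: Proposed new method: a one-pot, sterically directed formal C–H acyloxylation that closes a depside at the aryl–oxygen bond; the iridium trisboryl catalyst borylates the only ring B C–H without an ortho substituent (C4, para to the ester), and after HBpin is stripped off the triethylammonium salt of 4 converts Cu(OTf)2 into a divalent copper carboxylate that accepts the aryl group of 10 by carboxylate-assisted boron-to-copper transmetalation, is raised to a trivalent aryl copper carboxylate (disproportionation, O2 turnover) and forms the C(aryl)–O bond by reductive elimination, so bond formation occurs away from the two ortho groups that slow acyl transfer at the carbonyl of 4; triflate supplies no competing oxygen nucleophile (acetate would), B(OH)3 binds the pinacol that otherwise inhibits copper, and the tert-butyl ester keeps the ring B carboxyl out of the coupling; the closest known reaction types are Ir C–H borylation followed by Cu-mediated functionalisation and the Chan–Lam O-arylation of carboxylic acids with arylboronic acids, not shown so far for pinacol boronates made in situ, for di-ortho-substituted benzoic acids or for depsides; no stereocentre is formed.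

**Step 5**
Reactants: 11 tert-butyl 4-[(2,4-dimethoxy-6-pentylbenzoyl)oxy]-2-heptyl-6-methoxybenzoate
Product: 12 4-[(2,4-dimethoxy-6-pentylbenzoyl)oxy]-2-heptyl-6-methoxybenzoic acid (target)
Conditions: TFA/CH2Cl2 (1:4), 0 °C to rt, 2 h; evaporate cold
Reagents that add atoms: none
Why: Acidolysis of a tert-butyl ester (alkyl–oxygen cleavage with E1 loss of isobutene), which works without any nucleophile or base, so the hindered aryl ester and the three aryl methyl ethers are left untouched.

## Compound list
1 | 2,4-dimethoxy-6-methylbenzoic acid | Cc1cc(OC)cc(OC)c1C(=O)O | starting material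
2 | 1-bromobutane | CCCCBr | starting material
3 | dilithium 2-(lithiomethyl-type carbanion)-4,6-dimethoxybenzoate (ring A benzylic dianion) | [Li+].[Li+].[CH2-]c1cc(OC)cc(OC)c1C(=O)[O-] | intermediate
4 | 2,4-dimethoxy-6-pentylbenzoic acid | CCCCCc1cc(OC)cc(OC)c1C(=O)O | intermediate
5 | 2-methoxy-6-methylbenzoic acid | Cc1cccc(OC)c1C(=O)O | starting material
6 | 1-bromohexane | CCCCCCBr | starting material
7 | dilithium salt of the benzylic carbanion of 2-methoxy-6-methylbenzoate (ring B benzylic dianion) | [Li+].[Li+].[CH2-]c1cccc(OC)c1C(=O)[O-] | intermediate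
8 | 2-heptyl-6-methoxybenzoic acid | CCCCCCCc1cccc(OC)c1C(=O)O | intermediate
9 | tert-butyl 2-heptyl-6-methoxybenzoate | CCCCCCCc1cccc(OC)c1C(=O)OC(C)(C)C | intermediate
10 | tert-butyl 2-heptyl-6-methoxy-4-(4,4,5,5-tetramethyl-1,3,2-dioxaborolan-2-yl)benzoate | CCCCCCCc1cc(B2OC(C)(C)C(C)(C)O2)cc(OC)c1C(=O)OC(C)(C)C | intermediate
11 | tert-butyl 4-[(2,4-dimethoxy-6-pentylbenzoyl)oxy]-2-heptyl-6-methoxybenzoate | CCCCCCCc1cc(OC(=O)c2c(CCCCC)cc(OC)cc2OC)cc(OC)c1C(=O)OC(C)(C)C | intermediate
12 | 4-[(2,4-dimethoxy-6-pentylbenzoyl)oxy]-2-heptyl-6-methoxybenzoic acid (achiral) | CCCCCCCc1cc(OC(=O)c2c(CCCCC)cc(OC)cc2OC)cc(OC)c1C(=O)O | target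

## Step count
Total steps: 5.
Longest linear sequence: 4 steps (5 → 8 → 9 → 11 → 12, that is steps 2, 3, 4 and 5). Step 1 runs in parallel.

## Three steps most likely to fail

**Step 4 (proposed new step).**
- Risks: slow transmetalation of the pinacol boronate, oxidation of 10 to the phenol, protodeboronation, and copper-promoted decarboxylation of the electron-rich acid 4.
- Fallback (known chemistry only), from 9 back to 11. Compound 9 is borylated exactly as in the first half of step 4. Boronate 10 is then oxidised in the same flask with aqueous H2O2/NaOH in THF at 0 °C to tert-butyl 2-heptyl-4-hydroxy-6-methoxybenzoate F1, the established C–H borylation/oxidation route to phenols.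
- Acid 4 is converted with 1-chloro-N,N,2-trimethylprop-1-en-1-amine in CH2Cl2 into 2,4-dimethoxy-6-pentylbenzoyl chloride F2. Phenol F1 is acylated with F2 (Et3N, DMAP, CH2Cl2, 0 °C to rt) to give 11.
- This is the classical acyl C–O depside esterification and costs two more steps. Any phenol formed as a side product in step 4 is this same F1 and can be fed into the acylation.

**Step 1.**
- Risks: ring A is more electron-rich than ring B, so the benzylic protons are less acidic. The C3–H between the two methoxy groups may be metalated. Unreacted 1 is hard to separate from 4.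
- Fallback, from 2 back to 4. 1-Bromobutane 2 is converted (Mg, THF) into butylmagnesium bromide F3. This is coupled with commercial 3,5-dimethoxybenzyl bromide (COc1cc(CBr)cc(OC)c1) under Li2CuCl4 catalysis (Kochi-type sp3–sp3 coupling) to 1,3-dimethoxy-5-pentylbenzene F4.
- Vilsmeier–Haack formylation (POCl3, DMF) attacks para to one methoxy group and next to the chain, giving 2,4-dimethoxy-6-pentylbenzaldehyde F5. Pinnick oxidation (NaClO2, NaH2PO4, 2-methyl-2-butene, t-BuOH/H2O) gives 4.
- In this fallback the carboxyl carbon is added to a ring that already carries the chain, instead of the chain being grown on the acid.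

**Step 5.**
- Risks: acid-promoted protodecarboxylation of the electron-rich ring B acid, and tert-butylation of ring A by the released cation.
- Fallback, from 8 back to 12. Acid 8 is O-alkylated with 2,4,6-trimethylbenzyl chloride (K2CO3, DMF, 50 °C) to 2,4,6-trimethylbenzyl 2-heptyl-6-methoxybenzoate F6.
- The benzyl ring of F6 has only C–H bonds flanked by two methyl groups, so the iridium catalyst leaves it alone. An ordinary benzyl ester would be borylated.
- The protocol of step 4 then passes through the pinacol boronate 2,4,6-trimethylbenzyl 2-heptyl-6-methoxy-4-(4,4,5,5-tetramethyl-1,3,2-dioxaborolan-2-yl)benzoate F7. It gives the depside ester 2,4,6-trimethylbenzyl 4-[(2,4-dimethoxy-6-pentylbenzoyl)oxy]-2-heptyl-6-methoxybenzoate F8.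
- Neutral hydrogenolysis (H2, Pd/C, EtOAc, rt), the classical end game of depside synthesis, gives 12 without any acid.

## Further compounds
F1 | step 4 | tert-butyl 2-heptyl-4-hydroxy-6-methoxybenzoate | CCCCCCCc1cc(O)cc(OC)c1C(=O)OC(C)(C)C
F2 | step 4 | 2,4-dimethoxy-6-pentylbenzoyl chloride | CCCCCc1cc(OC)cc(OC)c1C(=O)Cl
F3 | step 1 | butylmagnesium bromide | CCCC[Mg]Br
F4 | step 1 | 1,3-dimethoxy-5-pentylbenzene | CCCCCc1cc(OC)cc(OC)c1
F5 | step 1 | 2,4-dimethoxy-6-pentylbenzaldehyde | CCCCCc1cc(OC)cc(OC)c1C=O
F6 | step 5 | 2,4,6-trimethylbenzyl 2-heptyl-6-methoxybenzoate | CCCCCCCc1cccc(OC)c1C(=O)OCc1c(C)cc(C)cc1C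
F7 | step 5 | 2,4,6-trimethylbenzyl 2-heptyl-6-methoxy-4-(4,4,5,5-tetramethyl-1,3,2-dioxaborolan-2-yl)benzoate | CCCCCCCc1cc(B2OC(C)(C)C(C)(C)O2)cc(OC)c1C(=O)OCc1c(C)cc(C)cc1C
F8 | step 5 | 2,4,6-trimethylbenzyl 4-[(2,4-dimethoxy-6-pentylbenzoyl)oxy]-2-heptyl-6-methoxybenzoate | CCCCCCCc1cc(OC(=O)c2c(CCCCC)cc(OC)cc2OC)cc(OC)c1C(=O)OCc1c(C)cc(C)cc1C
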